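## Retrosynthetic overview

1. The acid comes from Pinnick oxidation of the bicyclic aldehyde, which comes from an intramolecular Diels–Alder reaction (IMDA) of a linear hexaenal. The cyclohexene (C4–C5 and C3a–C7a bonds) and the cyclopentene (tether ring) close in this single step.
2. The hexaene is cut at C6–C7: a Pd-catalysed alkenyl–alkenyl coupling joins a phenyl-trienyl alane (west) to a C7 vinyl iodide (east).
3. The east vinyl iodide comes from an enyne by hydrozirconation/iodination. The enyne is cut at C1–C2: a new Ni-catalysed enantioconvergent alkenyl–propargyl coupling sets C1, the only stereocentre made by a reagent.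
4. The (Z)-dienyl partner comes from 1-butyne (bromoboration) and propargyl alcohol (carboalumination), joined by Negishi coupling.
5. The west dienyne comes from phenylacetylene by hydrozirconation, two ethynylations and one carboalumination.

Assumptions: atom labels follow indene numbering of the target (C1, C2, C3, C3a, C4, C5, C6, C7, C7a; side chain C1′–C4′). Compounds 1, 3, 7, 10 and 14 are bought. The sense of induction of the chiral ligand in step 11 must be assigned experimentally.

## Route

**Step 1**
Reactants: 1, phenylacetylene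
Product: 2, (E)-(2-iodovinyl)benzene
Conditions: Cp2Zr(H)Cl, THF, rt; then I2, 0 °C
Reagents that add atoms: iodine, II
Why: Hydrozirconation/iodination; syn addition puts Zr on the terminal carbon and iodinolysis retains geometry, giving only the E iodide.

**Step 2**
Reactants: 2; 3, ethynylmagnesium bromide
Product: 4, (E)-but-1-en-3-yn-1-ylbenzene
Conditions: 3, ZnBr2, THF, 0 °C; then 2, Pd(PPh3)4 (3 mol %), rt
Reagents that add atoms: none
Why: Negishi alkynylation with ethynylzinc bromide gives the terminal enyne directly with retention of alkene geometry.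

**Step 3**
Reactants: 4
Product: 5, [(1E,3E)-4-iodo-3-methylbuta-1,3-dien-1-yl]benzene
Conditions: Me3Al, Cp2ZrCl2 (25 mol %), CH2Cl2, 0 °C to rt; then I2, THF, −30 to 0 °C
Reagents that add atoms: trimethylaluminium, C[Al](C)C; iodine, II
Why: Zr-catalysed carboalumination adds Me and Al syn (Me on the internal carbon), and iodinolysis with retention gives the E trisubstituted iodide (C2′ methyl).

**Step 4**
Reactants: 5; 3, ethynylmagnesium bromide
Product: 6, [(1E,3E)-3-methylhexa-1,3-dien-5-yn-1-yl]benzene
Conditions: 3, ZnBr2, THF, 0 °C; then 5, Pd(PPh3)4 (3 mol %), rt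
Reagents that add atoms: none
Why: Second Negishi alkynylation, stereoretentive; the new alkyne carbons become C5 and C6.

**Step 5**
Reactants: 7, prop-2-yn-1-ol
Product: 8, (E)-3-iodo-2-methylprop-2-en-1-ol
Conditions: Me3Al (3 equiv), Cp2ZrCl2, CH2Cl2, rt; then I2, THF, −30 °C
Reagents that add atoms: trimethylaluminium, C[Al](C)C; iodine, II
Why: Zr-catalysed carboalumination of propargyl alcohol; syn Me/Al addition fixes the E geometry of the future C3a=C4 dienophile (C4 methyl, carboxyl carbon as CH2OH).

**Step 6**
Reactants: 8
Product: 9, (E)-tert-butyl[(3-iodo-2-methylallyl)oxy]dimethylsilane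
Conditions: TBSCl, imidazole, CH2Cl2, rt
Reagents that add atoms: tert-butyldimethylsilyl chloride, CC(C)(C)[Si](C)(C)Cl
Why: Standard silylation; keeping the dienophile at the alcohol level stops any cycloaddition before step 15.

**Step 7**
Reactants: 10, but-1-yne
Product: 11, 2-[(Z)-2-bromobut-1-en-1-yl]-4,4,5,5-tetramethyl-1,3,2-dioxaborolane
Conditions: BBr3, CH2Cl2, −78 °C to rt; then pinacol, rt
Reagents that add atoms: boron tribromide, BrB(Br)Br; pinacol, CC(C)(O)C(C)(C)O
Why: syn-Bromoboration of a terminal alkyne (Br internal, B terminal, cis) followed by esterification gives the Z bromoboronate that encodes the cis C1/C3a relationship of the cyclopentene alkene.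

**Step 8**
Reactants: 9; 11
Product: 12, tert-butyl{[(2E,4Z)-4-ethyl-2-methyl-5-(pinacolboryl)penta-2,4-dien-1-yl]oxy}dimethylsilane
Conditions: 9, t-BuLi (2.1 equiv), Et2O, −78 °C; ZnBr2, THF, −78 to 0 °C; then 11, Pd(t-Bu3P)2 (2 mol %), THF, rt
Reagents that add atoms: none
Why: Negishi alkenyl–alkenyl coupling at C–Br with retention on both partners (forms C3–C3a); the Bpin group is inert without base, and the E vinyllithium cannot undergo retro-Brook migration.

**Step 9**
Reactants: 12
Product: 13, tert-butyl{[(2E,4Z)-4-ethyl-5-iodo-2-methylpenta-2,4-dien-1-yl]oxy}dimethylsilane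
Conditions: NaOH (aq), THF, 0 °C; then I2, 0 °C to rt
Reagents that add atoms: iodine, II
Why: Base-mediated iododeboronation of an alkenylboronate proceeds with retention, giving the (Z)-dienyl iodide (I cis to C3a).

**Step 10**
Reactants: 14, pent-3-yn-2-ol (racemic)
Product: 15, 4-bromopent-2-yne (racemic)
Conditions: PBr3, pyridine (cat.), Et2O, 0 °C
Reagents that add atoms: phosphorus tribromide, BrP(Br)Br
Why: Standard conversion of a secondary propargylic alcohol to the bromide; the racemate is wanted.

**Step 11**
Reactants: 13; 15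
Product: 16, tert-butyl{[(2E,4Z,6R)-4-ethyl-2,6-dimethylnona-2,4-dien-7-yn-1-yl]oxy}dimethylsilane (chain C6 is target C1)
Conditions: 13, t-BuLi (2.1 equiv), Et2O, −78 °C; ZnCl2, THF, to 0 °C (1.3 equiv zinc reagent); then rac-15 (1.0 equiv), NiCl2·glyme (10 mol %), indanyl-pybox (13 mol %, enantiomer chosen to give 6R), DME, −20 °C
Reagents that add atoms: none
Why: Proposed new method: a Ni/pybox-catalysed enantioconvergent Negishi coupling of a racemic secondary propargylic bromide with a (Z)-dienylzinc reagent. An alkenyl–Ni(I) species abstracts Br from either enantiomer of 15 to give a planar propargylic radical, which is captured by the chiral alkenyl–Ni(II) complex and reductively eliminates from Ni(III) at the propargylic terminus, so both enantiomers converge on (R)-C1 while stereoretentive transmetalation keeps the Z geometry. The closest known reaction type is the Ni/pybox stereoconvergent Negishi arylation of racemic propargylic halides (alkenylzinc reagents are known in related Ni couplings of α-bromonitriles but not with propargylic electrophiles).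

**Step 12**
Reactants: 16
Product: 17, tert-butyl{[(2E,4Z,6R,7E)-4-ethyl-8-iodo-2,6-dimethylnona-2,4,7-trien-1-yl]oxy}dimethylsilane
Conditions: Cp2Zr(H)Cl (1.5 equiv), THF, rt to 40 °C; then I2, 0 °C
Reagents that add atoms: iodine, II
Why: Hydrozirconation of the internal alkyne equilibrates Zr to the less hindered, methyl-bearing carbon (C7); syn addition and retentive iodinolysis give the E iodide (I trans to C1). The trisubstituted diene and the TBS ether do not react.

**Step 13**
Reactants: 6; 17
Product: 18, tert-butyl{[(2E,4Z,6S,7E,9E,11E,13E)-4-ethyl-2,6,8,10,12-pentamethyl-14-phenyltetradeca-2,4,7,9,11,13-hexaen-1-yl]oxy}dimethylsilane (same spatial arrangement at C6 as 17; the descriptor changes only through CIP priorities)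
Conditions: 6, Me3Al (2 equiv), Cp2ZrCl2 (25 mol %), CH2Cl2, rt; remove volatiles; then 17, ZnCl2, Pd2(dba)3 (2.5 mol %), P(2-furyl)3 (10 mol %), THF, rt
Reagents that add atoms: trimethylaluminium, C[Al](C)C
Why: One-pot carboalumination and Pd/Zn-mediated alkenyl–alkenyl (Negishi) coupling. The syn Me/Al addition installs the C5 methyl and the E C5=C6 alkene, and the stereoretentive coupling forms C6–C7, completing the all-E diene.

**Step 14**
Reactants: 18
Product: 19, (2E,4Z,6S,7E,9E,11E,13E)-4-ethyl-2,6,8,10,12-pentamethyl-14-phenyltetradeca-2,4,7,9,11,13-hexaen-1-ol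
Conditions: TBAF, THF, 0 °C, dark
Reagents that add atoms: none
Why: Fluoride desilylation; the bis-allylic C–H is not acidic enough to be touched, and the unactivated dienophile does not cyclise.

**Step 15**
Reactants: 19
Product: 20, (2E,4Z,6S,7E,9E,11E,13E)-4-ethyl-2,6,8,10,12-pentamethyl-14-phenyltetradeca-2,4,7,9,11,13-hexaenal
Conditions: MnO2 (20 equiv), CH2Cl2, rt, dark
Reagents that add atoms: none
Why: Neutral allylic oxidation turns on the dienophile without base, so the C1 stereocentre and the alkene geometries survive.

**Step 16**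
Reactants: 20
Product: 21, (1R,3aR,4R,5S,7aS)-3-ethyl-1,4,5,7-tetramethyl-5-[(1E,3E)-2-methyl-4-phenylbuta-1,3-dien-1-yl]-3a,4,5,7a-tetrahydro-1H-indene-4-carbaldehyde
Conditions: PhMe (5 mM), BHT (cat.), 40–60 °C, dark
Reagents that add atoms: none
Why: Thermal IMDA forming C4–C5 and C3a–C7a. The E dienophile and E,E diene fix the C3a/C4 and C5/C7a relationships. The CHO-endo transition state gives the trans ring fusion with CHO cis to the side chain. A(1,3) strain between the C7 methyl and C1 puts C1–H in the diene plane, so the dienophile adds anti to the C1 methyl; C1 thereby sets the absolute configuration at C3a, C4, C5 and C7a.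

**Step 17**
Reactants: 21
Product: 22, zyggomphic acid B, (1R,3aR,4R,5S,7aS)-3-ethyl-1,4,5,7-tetramethyl-5-[(1E,3E)-2-methyl-4-phenylbuta-1,3-dien-1-yl]-3a,4,5,7a-tetrahydro-1H-indene-4-carboxylic acid
Conditions: NaClO2, NaH2PO4, 2-methyl-2-butene (excess), t-BuOH/H2O, 0 °C to rt
Reagents that add atoms: sodium chlorite, [Na+].[O-]Cl=O
Why: Pinnick oxidation of a non-enolisable quaternary aldehyde; the scavenger protects the alkenes, no stereocentre is affected, and hydrolysis of a hindered ester is avoided.

## Compound list

1 | phenylacetylene | C#Cc1ccccc1 | starting material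
2 | (E)-(2-iodovinyl)benzene | I/C=C/c1ccccc1 | intermediate
3 | ethynylmagnesium bromide | C#C[Mg]Br | starting material
4 | (E)-but-1-en-3-yn-1-ylbenzene | C#C/C=C/c1ccccc1 | intermediate
5 | [(1E,3E)-4-iodo-3-methylbuta-1,3-dien-1-yl]benzene | I/C=C(C)/C=C/c1ccccc1 | intermediate
6 | [(1E,3E)-3-methylhexa-1,3-dien-5-yn-1-yl]benzene | C#C/C=C(C)/C=C/c1ccccc1 | intermediate
7 | prop-2-yn-1-ol | C#CCO | starting material
8 | (E)-3-iodo-2-methylprop-2-en-1-ol | I/C=C(C)/CO | intermediate
9 | (E)-tert-butyl[(3-iodo-2-methylallyl)oxy]dimethylsilane | I/C=C(C)/CO[Si](C)(C)C(C)(C)C | intermediate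
10 | but-1-yne | CCC#C | starting material
11 | 2-[(Z)-2-bromobut-1-en-1-yl]-4,4,5,5-tetramethyl-1,3,2-dioxaborolane | CC/C(Br)=C/B1OC(C)(C)C(C)(C)O1 | intermediate
12 | (2E,4Z)-dienyl pinacolboronate TBS ether | CC/C(=C/B1OC(C)(C)C(C)(C)O1)/C=C(C)/CO[Si](C)(C)C(C)(C)C | intermediate
13 | (2E,4Z)-dienyl iodide TBS ether | CC/C(=C/I)/C=C(C)/CO[Si](C)(C)C(C)(C)C | intermediate
14 | pent-3-yn-2-ol (racemic) | CC#CC(C)O | starting material
15 | 4-bromopent-2-yne (racemic) | CC#CC(C)Br | intermediate
16 | (2E,4Z,6R)-dienyne TBS ether | CC#C[C@H](C)/C=C(/CC)\C=C(/C)CO[Si](C)(C)C(C)(C)C | intermediate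
17 | (2E,4Z,6R,7E)-trienyl iodide TBS ether | C/C(I)=C\[C@H](C)/C=C(/CC)\C=C(/C)CO[Si](C)(C)C(C)(C)C | intermediate
18 | (2E,4Z,6S,7E,9E,11E,13E)-hexaene TBS ether | c1ccccc1/C=C/C(C)=C/C(C)=C/C(C)=C/[C@H](C)/C=C(/CC)\C=C(/C)CO[Si](C)(C)C(C)(C)C | intermediate
19 | (2E,4Z,6S,7E,9E,11E,13E)-hexaen-1-ol | c1ccccc1/C=C/C(C)=C/C(C)=C/C(C)=C/[C@H](C)/C=C(/CC)\C=C(/C)CO | intermediate
20 | (2E,4Z,6S,7E,9E,11E,13E)-hexaenal | c1ccccc1/C=C/C(C)=C/C(C)=C/C(C)=C/[C@H](C)/C=C(/CC)\C=C(/C)C=O | intermediate
21 | bicyclic aldehyde (1R,3aR,4R,5S,7aS) | CCC1=C[C@@H](C)[C@@H]2C(C)=C[C@](C)(/C=C(C)/C=C/c3ccccc3)[C@](C)(C=O)[C@@H]12 | intermediate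
22 | zyggomphic acid B | CCC1=C[C@@H](C)[C@@H]2C(C)=C[C@](C)(/C=C(C)/C=C/c3ccccc3)[C@](C)(C(=O)O)[C@@H]12 | target

## Summary

Total step count: 17.
Longest linear sequence: 11 steps (5, 6, 8, 9, 11, 12, 13, 14, 15, 16, 17). The west branch (1–4) and the single-step branches (7, 10) converge on it.

Three steps most likely to fail:

1. **Step 11 (proposed new Ni-catalysed enantioconvergent alkenyl–propargyl coupling).** Risks are low ee with the hindered (Z)-dienylzinc, allenyl coupling, and homocoupling.
   Fallback (known chemistry, chiral pool): start from methyl (S)-3-hydroxy-2-methylpropanoate. PMB-protect, reduce with DIBAL to the aldehyde, and form the 1,1-dibromoalkene with CBr4/PPh3. Do a trans-selective Pd-catalysed Negishi ethylation, then a second stereoretentive Negishi coupling with the alkenylzinc from 9. Remove PMB, oxidise with DMP, and convert the aldehyde to the methyl alkyne (Corey–Fuchs, n-BuLi/MeI) to reach 16. This sample also serves to confirm the configuration of Ni-derived 16.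

2. **Step 16 (IMDA).** Risks are the endo/exo ratio (trans versus cis fusion), a competing [1,5]-H shift of the bis-allylic C1–H in the (Z)-diene, and polyene isomerisation.
   Fallback: cyclise a truncated diene and add the side chain late. Couple 17 with the alane from PMB-protected propargyl alcohol so that C5 carries Me and CH2OPMB, then run the IMDA on the simpler trienal. Afterwards convert C5–CH2OH to the methyl alkyne (oxidation, Ohira–Bestmann, MeI), hydrozirconate/iodinate, and Suzuki-couple with (E)-styryl-Bpin made from phenylacetylene.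

3. **Step 12 (regioselective hydrozirconation of the internal alkyne).** Risks are the C7/C7a regioisomer ratio and over-reaction of the diene with excess Schwartz reagent.
   Fallback: reverse the polarity of the union. Use NHC–Cu-catalysed protoboration of 16 (B2pin2, MeOH; boron goes to the methyl-bearing carbon) to make the C7 alkenyl-Bpin, and Suzuki-couple it with the isolated trienyl iodide obtained by carboalumination/iodinolysis of 6.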